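**Retrosynthetic overview**

1. Numbering: seven-membered ring C1(=CH2)–C2–C3(O-vanilloyl)–C4(H)–C5(Me)–C9–C10(OH); five-membered ring C4–C5–C6–C7–C8(OH, i-Pr). Azulene locants in the names: C1 = 6, C3 = 4, C4 = 3a, C5 = 8a, C8 = 3, C10 = 7.
2. Feature: the seven-membered ring has oxygen on C3 and C10 and a one-carbon branch on C1, so it maps onto a cyclohepta-1,4-diene (C1=C10, C3=C4) with two enol ethers and an ester, whose only stereocentre is quaternary C5. It is cut at C1–C2 and C5–C9 into a 2-siloxy diene (C2–C3–C4–C5) and a siloxyvinyl carbenoid (C1, C10, C9).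
3. Ring order: the five-membered ring is bought as 3-methylcyclopentenone and C2/C3 are attached by Stille coupling; the seven-membered ring is then closed in one step by cyclopropanation/Cope rearrangement under a chiral dirhodium catalyst, which sets C5.
4. The other stereocentres are relayed from C5 and C8: i-Pr adds to the C8 ketone anti to the C5 methyl, C4 is equilibrated to the trans ring fusion, C3 is reduced under direction of the C8 hydroxyl, C10 is reduced anti to the methyl and then inverted.
5. The two enol ethers carry different silyl groups (TES on O3, TIPS on O10), so that C3 can be unmasked, reduced and vanilloylated before the ester-derived C1 branch and O10 are turned into the methylene carbinol.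

Key step: step 7

Assumption: Rh2(S-PTAD)4 (dirhodium tetrakis[(S)-(1-adamantyl)(N-phthalimido)acetate], a tetracarboxylate of divalent rhodium) is taken to attack the enol-ether face that leads to the (1S,2R)-cyclopropane and hence the 8aR ring system; if this 1,1-disubstituted enol ether shows the opposite sense, Rh2(R-PTAD)4 is used with no other change.

**Route**

Step 1
Reactants: 1 3-methylcyclopent-2-en-1-one
Product: 3 2-bromo-3-methylcyclopent-2-en-1-one, via dibromo ketone 2 (not isolated)
Conditions: Br2 (1.05 equiv), CH2Cl2, 0 °C; then Et3N (1.5 equiv), 0 → 23 °C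
Reagents that add atoms: bromine, BrBr
Why: Bromine adds across the enone alkene and triethylamine removes HBr by E1cB elimination, the standard α-bromination of an enone.

Step 2
Reactants: 3 2-bromo-3-methylcyclopent-2-en-1-one, 4 tributyl(1-ethoxyethenyl)stannane
Product: 5 2-(1-ethoxyethenyl)-3-methylcyclopent-2-en-1-one
Conditions: Pd(PPh3)4 (5 mol %, zerovalent palladium), toluene, 100 °C; aq. KF work-up
Reagents that add atoms: none
Why: Stille cross-coupling of the α-bromo enone with the α-alkoxyvinylstannane places the masked acetyl group (C2, C3) on C4 without any regiochemical choice.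

Step 3
Reactants: 5 2-(1-ethoxyethenyl)-3-methylcyclopent-2-en-1-one
Product: 6 2-(2-bromoacetyl)-3-methylcyclopent-2-en-1-one
Conditions: N-bromosuccinimide (1.05 equiv), THF/H2O (5:1), 0 °C
Reagents that add atoms: N-bromosuccinimide, O=C1CCC(=O)N1Br; water, O
Why: Electrophilic bromination of the electron-rich enol ether and hydrolysis of the resulting oxocarbenium ion give the bromomethyl ketone, while the electron-poor tetrasubstituted enone alkene is left alone.

Step 4
Reactants: 6 2-(2-bromoacetyl)-3-methylcyclopent-2-en-1-one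
Product: 8 3-methyl-2-[1-(triethylsilyloxy)ethenyl]cyclopent-2-en-1-one, via zinc enolate 7 (not isolated)
Conditions: Zn dust (activated, 2 equiv), Et3SiCl (1.5 equiv), TMEDA (1.5 equiv), THF, 0 → 23 °C
Reagents that add atoms: chlorotriethylsilane, CC[Si](Cl)(CC)CC
Why: Reformatsky-type insertion of zinc into the C–Br bond gives the enolate of the acetyl group only, which is silylated on oxygen (reductive silylation of an α-bromo ketone); no base is present, so the more acidic γ-hydrogens of this alkylidene 1,3-diketone, which would misdirect a base-mediated silylation, are not touched.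

Step 5
Reactants: 9 methyl acetoacetate
Product: 10 methyl 2-diazo-3-oxobutanoate
Conditions: 4-acetamidobenzenesulfonyl azide (1.1 equiv), Et3N (1.2 equiv), MeCN, 0 → 23 °C
Reagents that add atoms: 4-acetamidobenzenesulfonyl azide, CC(=O)Nc1ccc(cc1)S(=O)(=O)N=[N+]=[N-]
Why: Regitz diazo transfer to the active methylene group.

Step 6
Reactants: 10 methyl 2-diazo-3-oxobutanoate
Product: 11 methyl 2-diazo-3-(triisopropylsilyloxy)but-3-enoate
Conditions: i-Pr3SiOTf (1.1 equiv), Et3N (1.3 equiv), CH2Cl2, 0 °C
Reagents that add atoms: triisopropylsilyl trifluoromethanesulfonate, CC(C)[Si](OS(=O)(=O)C(F)(F)F)(C(C)C)C(C)C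
Why: Soft enolisation and O-silylation of the acetyl group, the only enolisable position, give the siloxyvinyl diazoacetate; TIPS is chosen so that this enol ether later survives the fluoride and acetic acid conditions of steps 11 and 12.

Step 7
Reactants: 8 3-methyl-2-[1-(triethylsilyloxy)ethenyl]cyclopent-2-en-1-one, 11 methyl 2-diazo-3-(triisopropylsilyloxy)but-3-enoate
Product: 13 methyl (8aR)-8a-methyl-3-oxo-4-(triethylsilyloxy)-7-(triisopropylsilyloxy)-1,2,3,5,8,8a-hexahydroazulene-6-carboxylate, via divinylcyclopropane 12 (not isolated)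
Conditions: Rh2(S-PTAD)4 (1 mol %), 11 (1.5 equiv) added over 3 h to 8 in degassed 2,2-dimethylbutane/toluene (5:1), −20 → 23 °C; then toluene, 90 °C
Reagents that add atoms: none
Why: Proposed new method: the electrophilic rhodium siloxyvinylcarbenoid formed from 11 by loss of N2 is expected to cyclopropanate the terminal C2=C3 enol-ether alkene of 8 (forming C1–C2 and C1–C3, siloxyvinyl group cis to the cyclopentenone ring), and the cis-divinylcyclopropane 12 should then undergo a boat [3,3] Cope rearrangement that forms C5–C9 and breaks C1–C3; the closest known reaction type is the dirhodium-catalysed tandem cyclopropanation/Cope formal [4+3] cycloaddition of siloxyvinyldiazoacetates with dienes, which has not been shown for a 2-siloxy-3-acyl diene whose Cope terminus is a fully substituted ring carbon. The seven-membered ring is closed by the sigmatropic shift itself, a ring expansion of the cyclopropane in which the boat geometry makes both new ring alkenes cis, and not by an end-to-end cyclisation. The only stereocentre, quaternary C5, is controlled by the chiral catalyst, which selects the enantioface of the enol ether in the cyclopropanation, and the configuration of 12 is passed on stereospecifically through the boat transition state. Site selectivity between the enol ether, the tetrasubstituted enone alkene and the ketone oxygen is needed and is secured by the enol ether being the only electron-rich, unhindered alkene, while the cis arrangement follows the usual preference of donor/acceptor carbenoids. Because the C5 methyl points toward the cyclopropane in the boat, heating is planned once the diazo compound is consumed, and a hydrocarbon medium is used so that zwitterionic opening of the donor–acceptor cyclopropane, which would erase the stereochemistry, is disfavoured.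

Step 8
Reactants: 13 methyl (8aR)-8a-methyl-3-oxo-4-(triethylsilyloxy)-7-(triisopropylsilyloxy)-1,2,3,5,8,8a-hexahydroazulene-6-carboxylate, 14 isopropylmagnesium chloride
Product: 15 methyl (3R,8aR)-3-hydroxy-8a-methyl-3-(propan-2-yl)-4-(triethylsilyloxy)-7-(triisopropylsilyloxy)-1,2,3,5,8,8a-hexahydroazulene-6-carboxylate
Conditions: anhydrous CeCl3 (1.6 equiv), i-PrMgCl (1.5 equiv), THF, −78 °C, then 13; quench with aq. NaHCO3 at −78 °C; Et3N-deactivated silica
Reagents that add atoms: none
Why: 1,2-Addition of the organocerium reagent to the C8 ketone (the ester is a less electrophilic vinylogous carbonate) is expected from the face anti to the pseudo-axial C5 methyl, as in additions to ring-fused cyclopentanones with an angular methyl on the β-carbon, which sets C8 with the hydroxyl cis to the methyl; the weakly basic cerium reagent suppresses enolisation and β-hydride reduction.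

Step 9
Reactants: 15 methyl (3R,8aR)-3-hydroxy-8a-methyl-3-(propan-2-yl)-4-(triethylsilyloxy)-7-(triisopropylsilyloxy)-1,2,3,5,8,8a-hexahydroazulene-6-carboxylate
Product: 16 (3R,8aR)-6-(hydroxymethyl)-8a-methyl-3-(propan-2-yl)-4-(triethylsilyloxy)-7-(triisopropylsilyloxy)-1,2,3,5,8,8a-hexahydroazulen-3-ol
Conditions: i-Bu2AlH (4 equiv), CH2Cl2, −78 → −40 °C; aq. potassium sodium tartrate; crude product carried on
Reagents that add atoms: none
Why: Hydride reduction of the β-siloxy acrylate ester to the primary allylic alcohol, with both silyl enol ethers inert to the aluminium hydride and the tertiary hydroxyl carried as its aluminium alkoxide.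

Step 10
Reactants: 16 (3R,8aR)-6-(hydroxymethyl)-8a-methyl-3-(propan-2-yl)-4-(triethylsilyloxy)-7-(triisopropylsilyloxy)-1,2,3,5,8,8a-hexahydroazulen-3-ol
Product: 17 [(3R,8aR)-3-hydroxy-8a-methyl-3-(propan-2-yl)-4-(triethylsilyloxy)-7-(triisopropylsilyloxy)-1,2,3,5,8,8a-hexahydroazulen-6-yl]methyl acetate
Conditions: Ac2O (1.2 equiv), pyridine (3 equiv), DMAP (5 mol %), CH2Cl2, 0 °C
Reagents that add atoms: acetic anhydride, CC(=O)OC(C)=O
Why: DMAP-catalysed acetylation of the primary allylic alcohol only, the tertiary C8 hydroxyl being too hindered; the acetate protects this position and later serves as the leaving group that creates the methylene.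

Step 11
Reactants: 17 [(3R,8aR)-3-hydroxy-8a-methyl-3-(propan-2-yl)-4-(triethylsilyloxy)-7-(triisopropylsilyloxy)-1,2,3,5,8,8a-hexahydroazulen-6-yl]methyl acetate
Product: 19 [(3R,3aR,8aR)-3-hydroxy-8a-methyl-4-oxo-3-(propan-2-yl)-7-(triisopropylsilyloxy)-1,2,3,3a,4,5,8,8a-octahydroazulen-6-yl]methyl acetate, via cis-fused ketone 18 (not isolated)
Conditions: Bu4NF (1.1 equiv), AcOH (1.5 equiv), THF, −78 → −40 °C; then DBU (0.5 equiv), toluene, 23 °C
Reagents that add atoms: none
Why: Buffered fluoride cleaves the triethylsilyl enol ether much faster than the triisopropylsilyl one (steric discrimination at silicon) under non-acidic conditions that avoid Stork–Danheiser loss of the C8 hydroxyl, and DBU then equilibrates C4 through the enol to the trans-fused ketone, expected to be favoured because C3 lies anti to the isopropyl group and hydrogen-bonds to the cis C8 hydroxyl.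

Step 12
Reactants: 19 [(3R,3aR,8aR)-3-hydroxy-8a-methyl-4-oxo-3-(propan-2-yl)-7-(triisopropylsilyloxy)-1,2,3,3a,4,5,8,8a-octahydroazulen-6-yl]methyl acetate
Product: 20 [(3R,3aS,4S,8aR)-3,4-dihydroxy-8a-methyl-3-(propan-2-yl)-7-(triisopropylsilyloxy)-1,2,3,3a,4,5,8,8a-octahydroazulen-6-yl]methyl acetate
Conditions: Me4NBH(OAc)3 (5 equiv), MeCN/AcOH (1:1), −30 °C; aq. potassium sodium tartrate/NaHCO3
Reagents that add atoms: none
Why: Evans–Saksena reduction, in which the C8 hydroxyl binds boron and delivers hydride intramolecularly to the face of the C3 ketone on which it sits (the face of the C5 methyl), giving the 1,3-anti diol with O3 cis to the C4 hydrogen; this reagent does not reduce undirected ketones, esters or enol ethers.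

Step 13
Reactants: 21 vanillic acid
Product: 22 4-acetoxy-3-methoxybenzoic acid
Conditions: Ac2O (2.5 equiv), pyridine, 23 °C; then H2O/THF
Reagents that add atoms: acetic anhydride, CC(=O)OC(C)=O
Why: O-Acetylation masks the phenol so that the acid can be activated without self-condensation, the mixed anhydride at the carboxyl group being hydrolysed in the aqueous work-up.

Step 14
Reactants: 22 4-acetoxy-3-methoxybenzoic acid
Product: 23 4-acetoxy-3-methoxybenzoyl chloride
Conditions: (COCl)2 (1.5 equiv), DMF (cat.), CH2Cl2, 0 → 23 °C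
Reagents that add atoms: oxalyl chloride, O=C(Cl)C(Cl)=O
Why: Acid chloride formation with oxalyl chloride under Vilsmeier-type catalysis by DMF.

Step 15
Reactants: 20 [(3R,3aS,4S,8aR)-3,4-dihydroxy-8a-methyl-3-(propan-2-yl)-7-(triisopropylsilyloxy)-1,2,3,3a,4,5,8,8a-octahydroazulen-6-yl]methyl acetate, 23 4-acetoxy-3-methoxybenzoyl chloride
Product: 24 (3R,3aS,4S,8aR)-6-(acetoxymethyl)-3-hydroxy-8a-methyl-3-(propan-2-yl)-7-(triisopropylsilyloxy)-1,2,3,3a,4,5,8,8a-octahydroazulen-4-yl 4-acetoxy-3-methoxybenzoate
Conditions: 23 (2 equiv), pyridine (5 equiv), DMAP (0.1 equiv), CH2Cl2, 0 → 23 °C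
Reagents that add atoms: none
Why: Acylation of the secondary C3 alcohol by the acid chloride with nucleophilic catalysis, the tertiary C8 alcohol being unreactive; putting the vanilloyl group on now tells O3 apart from the still masked O10.

Step 16
Reactants: 24 (3R,3aS,4S,8aR)-6-(acetoxymethyl)-3-hydroxy-8a-methyl-3-(propan-2-yl)-7-(triisopropylsilyloxy)-1,2,3,3a,4,5,8,8a-octahydroazulen-4-yl 4-acetoxy-3-methoxybenzoate
Product: 26 (3R,3aS,4S,8aR)-3-hydroxy-8a-methyl-6-methylidene-7-oxo-3-(propan-2-yl)decahydroazulen-4-yl 4-acetoxy-3-methoxybenzoate, via acetoxy ketone 25 (not isolated)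
Conditions: Bu4NF (1.2 equiv), AcOH (1.2 equiv), THF, 0 °C; then Et3N (3 equiv), CH2Cl2, 0 → 23 °C
Reagents that add atoms: none
Why: Fluoride unmasks the C10 ketone from its silyl enol ether and triethylamine removes acetic acid from the β-acetoxy ketone by E1cB elimination to give the exocyclic enone; since C3 is no longer a ketone, the methylene cannot drift into an ene-dione.

Step 17
Reactants: 26 (3R,3aS,4S,8aR)-3-hydroxy-8a-methyl-6-methylidene-7-oxo-3-(propan-2-yl)decahydroazulen-4-yl 4-acetoxy-3-methoxybenzoate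
Product: 27 (3R,3aS,4S,7R,8aR)-3,7-dihydroxy-8a-methyl-6-methylidene-3-(propan-2-yl)decahydroazulen-4-yl 4-acetoxy-3-methoxybenzoate
Conditions: NaBH4 (1.5 equiv), CeCl3·7H2O (1.5 equiv), MeOH/THF (3:1), −78 °C
Reagents that add atoms: none
Why: Luche 1,2-reduction of the enone, in which hydride is expected to add to C10 from the face opposite the C5 methyl (axial and gauche to C10 in the chair-like seven-membered ring), giving the axial 10R alcohol cis to the methyl, i.e. the C10 epimer of the natural configuration.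

Step 18
Reactants: 27 (3R,3aS,4S,7R,8aR)-3,7-dihydroxy-8a-methyl-6-methylidene-3-(propan-2-yl)decahydroazulen-4-yl 4-acetoxy-3-methoxybenzoate, 28 4-nitrobenzoic acid
Product: 29 (3R,3aS,4S,7S,8aR)-4-[(4-acetoxy-3-methoxybenzoyl)oxy]-3-hydroxy-8a-methyl-6-methylidene-3-(propan-2-yl)decahydroazulen-7-yl 4-nitrobenzoate
Conditions: 28 (3 equiv), PPh3 (3 equiv), diisopropyl azodicarboxylate (3 equiv), toluene, 0 → 23 °C
Reagents that add atoms: none
Why: Mitsunobu reaction, in which SN2 displacement of the activated axial allylic oxygen by 4-nitrobenzoate from the unhindered face inverts C10 to the required S configuration, while the tertiary alcohol and the aryl esters are inert.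

Step 19
Reactants: 29 (3R,3aS,4S,7S,8aR)-4-[(4-acetoxy-3-methoxybenzoyl)oxy]-3-hydroxy-8a-methyl-6-methylidene-3-(propan-2-yl)decahydroazulen-7-yl 4-nitrobenzoate
Product: 30 (3R,3aS,4S,7S,8aR)-3,7-dihydroxy-8a-methyl-6-methylidene-3-(propan-2-yl)decahydroazulen-4-yl 4-hydroxy-3-methoxybenzoate (CNP0330487.1)
Conditions: K2CO3 (0.3 equiv), MeOH, 0 → 23 °C; aq. NH4Cl
Reagents that add atoms: none
Why: Base-catalysed transesterification removes the electron-poor 4-nitrobenzoate and the aryl acetate, whereas the secondary vanillate, deactivated as its phenoxide once the acetate is gone, should survive.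

**Compound list**

1 | 3-methylcyclopent-2-en-1-one | CC1=CC(=O)CC1 | starting material
2 | 2,3-dibromo-3-methylcyclopentan-1-one (racemic) | CC1(Br)CCC(=O)C1Br | intermediate
3 | 2-bromo-3-methylcyclopent-2-en-1-one | CC1=C(Br)C(=O)CC1 | intermediate
4 | tributyl(1-ethoxyethenyl)stannane | CCCC[Sn](CCCC)(CCCC)C(=C)OCC | starting material
5 | 2-(1-ethoxyethenyl)-3-methylcyclopent-2-en-1-one | C=C(OCC)C1=C(C)CCC1=O | intermediate
6 | 2-(2-bromoacetyl)-3-methylcyclopent-2-en-1-one | O=C(CBr)C1=C(C)CCC1=O | intermediate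
7 | bromozinc enolate of 6, bromo{[1-(2-methyl-5-oxocyclopent-1-en-1-yl)ethenyl]oxy}zinc | C=C(O[Zn]Br)C1=C(C)CCC1=O | intermediate
8 | 3-methyl-2-[1-(triethylsilyloxy)ethenyl]cyclopent-2-en-1-one | C=C(O[Si](CC)(CC)CC)C1=C(C)CCC1=O | intermediate
9 | methyl acetoacetate | COC(=O)CC(C)=O | starting material
10 | methyl 2-diazo-3-oxobutanoate | COC(=O)C(=[N+]=[N-])C(C)=O | intermediate
11 | methyl 2-diazo-3-(triisopropylsilyloxy)but-3-enoate | C=C(O[Si](C(C)C)(C(C)C)C(C)C)C(=[N+]=[N-])C(=O)OC | intermediate
12 | methyl (1S,2R)-2-(2-methyl-5-oxocyclopent-1-en-1-yl)-2-(triethylsilyloxy)-1-[1-(triisopropylsilyloxy)ethenyl]cyclopropane-1-carboxylate | COC(=O)[C@]1(C(=C)O[Si](C(C)C)(C(C)C)C(C)C)C[C@@]1(O[Si](CC)(CC)CC)C2=C(C)CCC2=O | intermediate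
13 | methyl (8aR)-8a-methyl-3-oxo-4-(triethylsilyloxy)-7-(triisopropylsilyloxy)-1,2,3,5,8,8a-hexahydroazulene-6-carboxylate | COC(=O)C1=C(O[Si](C(C)C)(C(C)C)C(C)C)C[C@@]2(C)CCC(=O)C2=C(O[Si](CC)(CC)CC)C1 | intermediate
14 | isopropylmagnesium chloride | CC(C)[Mg]Cl | starting material
15 | methyl (3R,8aR)-3-hydroxy-8a-methyl-3-(propan-2-yl)-4-(triethylsilyloxy)-7-(triisopropylsilyloxy)-1,2,3,5,8,8a-hexahydroazulene-6-carboxylate | COC(=O)C1=C(O[Si](C(C)C)(C(C)C)C(C)C)C[C@@]2(C)CC[C@@](O)(C(C)C)C2=C(O[Si](CC)(CC)CC)C1 | intermediate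
16 | (3R,8aR)-6-(hydroxymethyl)-8a-methyl-3-(propan-2-yl)-4-(triethylsilyloxy)-7-(triisopropylsilyloxy)-1,2,3,5,8,8a-hexahydroazulen-3-ol | OCC1=C(O[Si](C(C)C)(C(C)C)C(C)C)C[C@@]2(C)CC[C@@](O)(C(C)C)C2=C(O[Si](CC)(CC)CC)C1 | intermediate
17 | [(3R,8aR)-3-hydroxy-8a-methyl-3-(propan-2-yl)-4-(triethylsilyloxy)-7-(triisopropylsilyloxy)-1,2,3,5,8,8a-hexahydroazulen-6-yl]methyl acetate | CC(=O)OCC1=C(O[Si](C(C)C)(C(C)C)C(C)C)C[C@@]2(C)CC[C@@](O)(C(C)C)C2=C(O[Si](CC)(CC)CC)C1 | intermediate
18 | [(3R,3aS,8aR)-3-hydroxy-8a-methyl-4-oxo-3-(propan-2-yl)-7-(triisopropylsilyloxy)-1,2,3,3a,4,5,8,8a-octahydroazulen-6-yl]methyl acetate (cis-fused) | CC(=O)OCC1=C(O[Si](C(C)C)(C(C)C)C(C)C)C[C@@]2(C)CC[C@@](O)(C(C)C)[C@H]2C(=O)C1 | intermediate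
19 | [(3R,3aR,8aR)-3-hydroxy-8a-methyl-4-oxo-3-(propan-2-yl)-7-(triisopropylsilyloxy)-1,2,3,3a,4,5,8,8a-octahydroazulen-6-yl]methyl acetate (trans-fused) | CC(=O)OCC1=C(O[Si](C(C)C)(C(C)C)C(C)C)C[C@@]2(C)CC[C@@](O)(C(C)C)[C@@H]2C(=O)C1 | intermediate
20 | [(3R,3aS,4S,8aR)-3,4-dihydroxy-8a-methyl-3-(propan-2-yl)-7-(triisopropylsilyloxy)-1,2,3,3a,4,5,8,8a-octahydroazulen-6-yl]methyl acetate | CC(=O)OCC1=C(O[Si](C(C)C)(C(C)C)C(C)C)C[C@@]2(C)CC[C@@](O)(C(C)C)[C@@H]2[C@@H](O)C1 | intermediate
21 | vanillic acid | COc1cc(C(=O)O)ccc1O | starting material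
22 | 4-acetoxy-3-methoxybenzoic acid | COc1cc(C(=O)O)ccc1OC(C)=O | intermediate
23 | 4-acetoxy-3-methoxybenzoyl chloride | COc1cc(C(Cl)=O)ccc1OC(C)=O | intermediate
24 | (3R,3aS,4S,8aR)-6-(acetoxymethyl)-3-hydroxy-8a-methyl-3-(propan-2-yl)-7-(triisopropylsilyloxy)-1,2,3,3a,4,5,8,8a-octahydroazulen-4-yl 4-acetoxy-3-methoxybenzoate | CC(=O)OCC1=C(O[Si](C(C)C)(C(C)C)C(C)C)C[C@@]2(C)CC[C@@](O)(C(C)C)[C@@H]2[C@@H](OC(=O)c2ccc(OC(C)=O)c(OC)c2)C1 | intermediate
25 | (3R,3aS,4S,8aR)-6-(acetoxymethyl)-3-hydroxy-8a-methyl-7-oxo-3-(propan-2-yl)decahydroazulen-4-yl 4-acetoxy-3-methoxybenzoate (both C6 epimers) | CC(=O)OCC1C(=O)C[C@@]2(C)CC[C@@](O)(C(C)C)[C@@H]2[C@@H](OC(=O)c2ccc(OC(C)=O)c(OC)c2)C1 | intermediate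
26 | (3R,3aS,4S,8aR)-3-hydroxy-8a-methyl-6-methylidene-7-oxo-3-(propan-2-yl)decahydroazulen-4-yl 4-acetoxy-3-methoxybenzoate | C=C1C(=O)C[C@@]2(C)CC[C@@](O)(C(C)C)[C@@H]2[C@@H](OC(=O)c2ccc(OC(C)=O)c(OC)c2)C1 | intermediate
27 | (3R,3aS,4S,7R,8aR)-3,7-dihydroxy-8a-methyl-6-methylidene-3-(propan-2-yl)decahydroazulen-4-yl 4-acetoxy-3-methoxybenzoate | C=C1[C@H](O)C[C@@]2(C)CC[C@@](O)(C(C)C)[C@@H]2[C@@H](OC(=O)c2ccc(OC(C)=O)c(OC)c2)C1 | intermediate
28 | 4-nitrobenzoic acid | O=C(O)c1ccc(cc1)[N+](=O)[O-] | starting material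
29 | (3R,3aS,4S,7S,8aR)-4-[(4-acetoxy-3-methoxybenzoyl)oxy]-3-hydroxy-8a-methyl-6-methylidene-3-(propan-2-yl)decahydroazulen-7-yl 4-nitrobenzoate | C=C1[C@@H](OC(=O)c2ccc(cc2)[N+](=O)[O-])C[C@@]2(C)CC[C@@](O)(C(C)C)[C@@H]2[C@@H](OC(=O)c2ccc(OC(C)=O)c(OC)c2)C1 | intermediate
30 | (3R,3aS,4S,7S,8aR)-3,7-dihydroxy-8a-methyl-6-methylidene-3-(propan-2-yl)decahydroazulen-4-yl 4-hydroxy-3-methoxybenzoate | C=C1C[C@H](OC(=O)c2ccc(O)c(OC)c2)[C@@H]2[C@](C)(CC[C@@]2(O)C(C)C)C[C@@H]1O | target

**Step count and risks**

Total steps: 19. Longest linear sequence: 15 steps (1–4, 7–12, 15–19).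

Step 7. The Cope rearrangement of 12 may be too slow, because the C5 methyl is forced over the cyclopropane in the boat. Zwitterionic opening of the donor–acceptor cyclopropane or a vinylogous [3+2] pathway could then take over, with loss of material and of enantiomeric purity at C5. The fallback uses known chemistry, sets out from 1 and comes back at 13:
- Copper-catalysed asymmetric conjugate addition of a vinylaluminium reagent to 1 (Cu(OTf)2, chiral imidazolinium carbene ligand, (i-Bu)2AlCH=CH2) would set C5 and give (3S)-3-ethenyl-3-methylcyclopentan-1-one F1.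
- Aldehyde-selective Wacker oxidation (PdCl2(PhCN)2, CuCl2, AgNO2, O2) would give 2-[(1R)-1-methyl-3-oxocyclopentyl]acetaldehyde F2.
- Roskamp homologation with methyl diazoacetate and SnCl2 would give methyl 4-[(1S)-1-methyl-3-oxocyclopentyl]-3-oxobutanoate F3.
- C-Alkylation with methyl bromoacetate (K2CO3, acetone) would give dimethyl 2-{2-[(1S)-1-methyl-3-oxocyclopentyl]acetyl}butanedioate F4.
- An intramolecular Claisen condensation (KOt-Bu, THF, high dilution), in which only the C4 enolate of the cyclopentanone can reach the acetate carbonyl, would close the seven-membered ring to methyl (8aR)-8a-methyl-3,4,7-trioxodecahydroazulene-6-carboxylate F5.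
- Silylation of the more acidic 1,3-diketone (Et3SiCl, Et3N) would give methyl (8aR)-8a-methyl-3,7-dioxo-4-(triethylsilyloxy)-1,2,3,5,6,7,8,8a-octahydroazulene-6-carboxylate F6, and silylation of the β-keto ester (i-Pr3SiOTf, Et3N) would then give 13.

Step 11. The C4 methine, flanked by two quaternary carbons, may enolise too slowly under DBU, or the free tertiary β-hydroxy ketone may open by retro-aldol reaction or dehydrate before the trans ring fusion is reached. The fallback sets out from the mixture of 18 and 19 and comes back at 19. Instead of avoiding the retro-aldol reaction it uses it: a catalytic amount of KOt-Bu in t-BuOH/THF at 0 °C would open the aldol to the seco-diketone [(4R)-4-methyl-4-(4-methyl-3-oxopentyl)-6-oxo-2-(triisopropylsilyloxy)cyclohept-1-en-1-yl]methyl acetate F7 and let it close again under thermodynamic control. This should funnel C4 and C8 together into the diastereomer with trans ring fusion and isopropyl anti to both C3 and the C5 methyl, and would also correct material of the wrong C8 configuration.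

Step 8. Facial selectivity at C8 may be poor, because the C5 methyl and the C9 methylene flank the ketone almost symmetrically while C4 is still trigonal. The fallback sets out from 13 and comes back at 15. It replaces substrate control by reagent control: catalytic asymmetric addition of i-Pr2Zn in the presence of Ti(Oi-Pr)4 and a chiral camphorsulfonamide-derived bis(sulfonamide) diol ligand, using the ligand enantiomer that delivers isopropyl to the face anti to the C5 methyl. The product is again 15 (new compounds: none F0).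

**Further compounds**

F1 | step 7 | (3S)-3-ethenyl-3-methylcyclopentan-1-one | C=C[C@@]1(C)CCC(=O)C1
F2 | step 7 | 2-[(1R)-1-methyl-3-oxocyclopentyl]acetaldehyde | O=CC[C@@]1(C)CCC(=O)C1
F3 | step 7 | methyl 4-[(1S)-1-methyl-3-oxocyclopentyl]-3-oxobutanoate | COC(=O)CC(=O)C[C@@]1(C)CCC(=O)C1
F4 | step 7 | dimethyl 2-{2-[(1S)-1-methyl-3-oxocyclopentyl]acetyl}butanedioate (both C2 epimers) | COC(=O)CC(C(=O)OC)C(=O)C[C@@]1(C)CCC(=O)C1
F5 | step 7 | methyl (8aR)-8a-methyl-3,4,7-trioxodecahydroazulene-6-carboxylate (tautomer mixture) | COC(=O)C1CC(=O)C2C(=O)CC[C@]2(C)CC1=O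
F6 | step 7 | methyl (8aR)-8a-methyl-3,7-dioxo-4-(triethylsilyloxy)-1,2,3,5,6,7,8,8a-octahydroazulene-6-carboxylate | COC(=O)C1CC(O[Si](CC)(CC)CC)=C2C(=O)CC[C@]2(C)CC1=O
F7 | step 11 | [(4R)-4-methyl-4-(4-methyl-3-oxopentyl)-6-oxo-2-(triisopropylsilyloxy)cyclohept-1-en-1-yl]methyl acetate | CC(=O)OCC1=C(O[Si](C(C)C)(C(C)C)C(C)C)C[C@@](C)(CCC(=O)C(C)C)CC(=O)C1
F0 | step 8 | none | none
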